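**Remark on the chemistry:** tert-butoxyacetic acid 1 and 1-(benzyloxy)-4-ethynylbenzene 10 are taken as purchasable, and the single stereocentre is taken as S, as the stereo-SMILES reads.

## Analysis of the target

The target 26 is a p-terphenyl whose central benzene ring is fully substituted: C1' carries the (3S)-3-hydroxybutanoyloxy group, C2' a free hydroxyl, C3' a 4-hydroxyphenyl ring, C4' the 3-phenylpropanoyloxy group, C5' a free hydroxyl and C6' the second 4-hydroxyphenyl ring. It is the hydroquinone form of a 2,5-diaryl-3,6-dihydroxy-1,4-benzoquinone in which the two para-related enolic oxygens carry two different acyl groups. The only stereocentre is C3 of the hydroxybutanoyl chain; it is remote, relates to no other stereo-element and can be bought. The sensitive points are the electron-rich hydroquinone (air oxidation), the two aryl esters that each sit ortho to a free phenol (1,2-acyl shift, hydrolysis) and the β-hydroxy ester (elimination to a crotonate). The difficulty is not the carbon skeleton but the four oxygens of the central ring, which are equivalent in the parent skeleton, so that a symmetrical tetraoxygenated ring can only be hetero-acylated statistically. Because the core has a twofold axis, only one hetero-diester exists; it is therefore enough to fix which para pair is acylated and to acylate its two oxygens one after the other. The strategy rests on the ring sequence O–aryl–O–O–aryl–O, which divides into a C3 piece C(O)–C(O)–C(aryl), a C2 piece C(aryl)–C(O) and one C(O). These are an α-alkoxy styryl carbene, an aryl ynol ether and carbon monoxide, and each oxygen then enters with its own substituent.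

## Retrosynthetic reasoning

**26 from 25.** The last operation changes only the oxidation level and removes protecting groups. The hydroquinone is taken back to quinone 25, and the three hydroxyls outside the central ring are taken back to benzyl ethers. One hydrogenation then does everything, and the air-sensitive, migration-prone hydroquinone exists only in the final flask.

**25 from 20 and 23.** The ester C–O bond of the hydroxybutanoyl group is cut last, so the chiral piece is used latest. Its partner is hydroxyquinone 20, which has a single free enolic hydroxyl. Acid 23 (activated as chloride 24) comes from ester 22 and this from the chiral-pool ester 21. The benzyl ether on C3 is chosen so that it falls in the final hydrogenation.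

**20 from 17 and 18.** The 3-phenylpropanoyl ester is cut next. Hydroxyquinone 17 has one free enolic oxygen (O2) and one tert-butyl-protected oxygen (O5), so acylation with chloride 18 to give 19 needs no statistics. Acidolysis of the tert-butyl group of 19 then frees O5 as 20. The forward steps have to keep the first ester through the acid treatment.

**17 from 15.** The quinone carbonyls are traced to a para-related OH/OMe pair, and the enolic hydroxyl to a silyl ether. Oxidative demethylation of phenol 15 gives silyloxyquinone 16, and desilylation gives 17. In 15 the four oxygens therefore have four roles: OH and OMe become the quinone (and finally the two free hydroxyls), and O-silyl and O-tert-butyl are the two acylation sites, released in that order.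

**15 from 9 and 13 (key disconnection).** Three C–C bonds of the central ring are cut: C4–C3, C2–C1 and C1–C6. This gives carbene complex 9 (C4, C5, C6 with OMe, O-tert-butyl and aryl), siloxyalkyne 13 (C3, C2 with aryl and O-silyl) and one carbonyl ligand of 9 (C1, the phenol carbon). No other cut of this ring delivers the oxygens already differentiated. The forward reaction has to insert the alkyne with its oxygen-bearing carbon next to the carbonyl-derived carbon.

**9 from 5 and 6.** The chromium–carbon bond is cut to the pentacarbonylchromate dianion (from 6) and acid chloride 7, through acylchromate 8. An organolithium route is avoided because the benzyl ether would not survive it. Acid 5 is cut at its C=C bond to aldehyde 3 and ester 2, made from acid 1, through ester 4. The condensation should give the Z alkene (aryl trans to the carboxyl carbon), which is the geometry that places hydrogen on the inside of the later ring closure.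

**13 from 10.** The C–O bond of the ynol ether is cut: alkyne 10 is deprotonated to 11, oxidised to ynolate 12 and silylated on oxygen.

## Alternatives that were turned down

**Alternative 1:** The central ring is cut at its two C–C bonds between C3 of one arylpyruvate unit and C1 of the other. In the forward sense an atromentin-synthetase-type enzyme condenses two molecules of 4-hydroxyphenylpyruvic acid A2 head to tail to give atromentin A1.
- For: one aqueous step, no protecting groups, no metal, and the para-terphenyl connectivity is guaranteed. On step count to the skeleton it is clearly stronger than the chosen route.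
- Against: A1 is symmetrical, with two equivalent enolic hydroxyls and two free phenols. Placing two different acyl groups is then statistical, the phenols compete, and protecting them afterwards runs against the acidity order (the enolic hydroxyls react first). Enzyme production, cofactor supply and scale are further burdens.
- Comparison: the chosen route is longer to the ring but delivers the ring with the acylation sites already distinguished and the phenols already protected.

**Alternative 2:** Here the outer rings are disconnected, four C–C bonds in all. Two molecules of diene A4 (1-methoxy-3-(trimethylsilyloxy)buta-1,3-diene) add to the two 1-(phenylsulfonyl)vinyl groups of the central-ring precursor A5. Acid and then base strip the silyl enol ether, the methoxy group and the sulfonyl group, and both 4-hydroxyphenyl rings of terphenyldiol A3 appear.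
- For: a known reaction type, matched polarisation that fixes the para-hydroxy pattern, two-directional, metal-free. In certainty of the ring-forming step it is stronger than the chosen route.
- Against: it builds the two rings that are available as simple benzene derivatives and leaves the central ring with four identical methoxy groups. Their removal needs a strong Lewis acid, and the hetero-acylation is again statistical. A5 itself needs several steps on a crowded hexasubstituted ring, and its twisted 1,1-disubstituted vinyl sulfones are poor dienophiles.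
- Comparison: the chosen route places its one uncertain step where the real problem of the target lies.

**Alternative 3:** The central ring is cut into three alkynes. RhCl(PPh3)3 A9 (monovalent rhodium) joins the silicon-tethered bis(aryl ynol ether) A7 with di-tert-butoxyethyne A8 to give benzodioxasilole A6, forming three C–C bonds.
- For: the whole ring with all six substituents in one step, the tether enforces the para arrangement of the aryl groups, and both aryl halves come from one alkyne. In convergence it equals or exceeds the chosen route.
- Against: the oxygens emerge differentiated in ortho pairs (the silylene-bridged pair and the di-tert-butoxy pair), whereas the target needs para pairs and, within the acylated pair, two different acyl groups. Each pair would still have to be split statistically, and freeing the bridged pair gives a catechol with its ortho-quinone chemistry. A7 and A8 are fragile (tert-butyl ynol ethers fragment to ketenes on warming), and three electron-rich alkynes are poor partners for cyclotrimerisation.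
- Comparison: the chosen route gives four distinct oxygens with the correct para pairing.

Key step: step 5

## Route

Step 1
Reactants: 1 tert-butoxyacetic acid
Product: 2 methyl 2-(tert-butoxy)acetate
Conditions: MeI, K2CO3, DMF, 25 °C
Reagents that add atoms: iodomethane, CI
Why: O-Alkylation of the potassium carboxylate (SN2 esterification) needs no acid, so the tert-butyl ether is not at risk.

Step 2
Reactants: 2 methyl 2-(tert-butoxy)acetate; 3 4-(benzyloxy)benzaldehyde
Product: 5 (2Z)-3-[4-(benzyloxy)phenyl]-2-tert-butoxyprop-2-enoic acid, via methyl ester 4 (not isolated)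
Conditions: NaOMe, MeOH, 65 °C; then NaOH, H2O, 65 °C; then 1 M HCl to pH 3, 0 °C
Reagents that add atoms: sodium hydroxide, [Na+].[OH-]
Why: Claisen-type aldol condensation of an α-alkoxy ester with a non-enolisable aryl aldehyde, E1cB dehydration and saponification in one pot; the conjugated product should settle in the Z form (aryl trans to the carboxyl group), and the basic medium leaves both ethers alone.

Step 3
Reactants: 5 (2Z)-3-[4-(benzyloxy)phenyl]-2-tert-butoxyprop-2-enoic acid; 6 hexacarbonylchromium Cr(CO)6
Product: 9 pentacarbonyl{(2Z)-3-[4-(benzyloxy)phenyl]-2-tert-butoxy-1-methoxyprop-2-en-1-ylidene}chromium, via acid chloride 7 (not isolated), via sodium acylchromate 8 (not isolated)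
Conditions: 5, Me2C=C(Cl)NMe2, CH2Cl2, 0 → 25 °C; then Na2Cr(CO)5 [from 6, NaC10H8, THF, −78 °C], THF, −78 → 0 °C; then Me3OBF4, CH2Cl2, 0 °C
Reagents that add atoms: trimethyloxonium tetrafluoroborate, C[O+](C)C.F[B-](F)(F)F
Why: The pentacarbonylchromate dianion is acylated at chromium by the acid chloride and the acylchromate is O-methylated by the oxonium salt (acid chloride route to Fischer carbene complexes of zerovalent chromium); no organolithium is used, which would attack the benzylic CH2 of the aryl benzyl ether, and the neutral chloroenamine makes the chloride without HCl.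

Step 4
Reactants: 10 1-(benzyloxy)-4-ethynylbenzene
Product: 13 ({[4-(benzyloxy)phenyl]ethynyl}oxy)tri(propan-2-yl)silane, via lithium acetylide 11 (not isolated), via lithium ynolate 12 (not isolated)
Conditions: LiN(SiMe3)2, THF, −78 °C; then t-BuOOLi [from t-BuOOH, LiN(SiMe3)2, THF, −78 °C], −78 → 0 °C; then iPr3SiOSO2CF3, −78 → 0 °C
Reagents that add atoms: tert-butyl hydroperoxide, CC(C)(C)OO; triisopropylsilyl trifluoromethanesulfonate, CC(C)[Si](OS(=O)(=O)C(F)(F)F)(C(C)C)C(C)C
Why: The lithium acetylide is oxidised by the lithium peroxide with oxygen transfer to carbon, and the ynolate is trapped on oxygen by the hard, bulky silyl triflate (ynolate oxidation and O-silylation); the amide base does not touch the benzyl ether, and the triisopropylsilyl group makes the ynol ether stable enough to purify on deactivated silica.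

Step 5
Reactants: 9 pentacarbonyl{(2Z)-3-[4-(benzyloxy)phenyl]-2-tert-butoxy-1-methoxyprop-2-en-1-ylidene}chromium; 13 ({[4-(benzyloxy)phenyl]ethynyl}oxy)tri(propan-2-yl)silane
Product: 15 3,6-bis[4-(benzyloxy)phenyl]-5-tert-butoxy-4-methoxy-2-[(triisopropylsilyl)oxy]phenol, via tricarbonylchromium arene complex 14 (not isolated)
Conditions: 13 (1.5 equiv), THF (0.05 M), 50 °C, Ar, dark; then air, CH2Cl2, 25 °C
Reagents that add atoms: none
Why: Proposed new method: after loss of one CO from the zerovalent chromium carbene 9, ynol ether 13 should insert into the Cr=C bond with its nucleophilic aryl-bearing carbon bonding to the electrophilic carbene carbon, so that the siloxy-bearing carbon becomes the new carbene centre. CO insertion there gives a chromium-bound dienylketene, which closes the benzene ring by 6π electrocyclisation between the ketene carbon and the styryl β-carbon; the cyclohexadienone then tautomerises to the phenol, held first as η6 complex 14 and freed by air. The closest known reaction type is the Dötz benzannulation of alkenyl(alkoxy)carbene chromium complexes, α-alkoxyalkenyl ones included, with ordinary alkynes, and the benzannulation of alkoxy(dienyl)carbene complexes to ortho-alkoxyphenols covers the second half of the sequence; a siloxyalkyne as the two-carbon partner is new. One ring closes, in the 6π-electrocyclic mode, with three new C–C bonds in all, and no stereocentre arises. The step needs one regiochemistry of insertion, the oxygen-bearing alkyne carbon next to the CO-derived carbon. The polarisation of the O–C≡C unit secures it electronically, and the bulk of the triisopropylsilyloxy group points the same way, since the larger alkyne substituent normally ends next to the new hydroxyl. The Z geometry of 9 puts hydrogen, not aryl, on the inside of the closing terminus.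

Step 6
Reactants: 15 3,6-bis[4-(benzyloxy)phenyl]-5-tert-butoxy-4-methoxy-2-[(triisopropylsilyl)oxy]phenol
Product: 17 2,5-bis[4-(benzyloxy)phenyl]-3-tert-butoxy-6-hydroxycyclohexa-2,5-diene-1,4-dione, via silyloxyquinone 16 (not isolated)
Conditions: PhI(OAc)2, MeCN/H2O (5:1), 0 °C; then Et3N·3HF, 0 → 25 °C
Reagents that add atoms: water, O
Why: Oxidative demethylation of a 4-methoxyphenol by a hypervalent iodine reagent, in which water adds para and the methoxy group leaves as the alcohol, so the quinone carbonyls arise at the OH/OMe pair; the silyl group on O2 blocks the ortho-quinone path and acetic acid is the only acid set free, so the tert-butyl ether should survive. The silyl vinylogous ester of 16 is then cleaved by fluoride more readily than anything else in the molecule.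

Step 7
Reactants: 17 2,5-bis[4-(benzyloxy)phenyl]-3-tert-butoxy-6-hydroxycyclohexa-2,5-diene-1,4-dione; 18 3-phenylpropanoyl chloride
Product: 19 2,5-bis[4-(benzyloxy)phenyl]-4-tert-butoxy-3,6-dioxocyclohexa-1,4-dien-1-yl 3-phenylpropanoate
Conditions: iPr2NEt, CH2Cl2, −20 → 0 °C
Reagents that add atoms: none
Why: O-Acylation of the vinylogous carboxylate of 17; reaction at O2 keeps the para-quinone and is the less hindered site, whereas the other oxygen, next to the tert-butoxy group, would give an ortho-quinone.

Step 8
Reactants: 19 2,5-bis[4-(benzyloxy)phenyl]-4-tert-butoxy-3,6-dioxocyclohexa-1,4-dien-1-yl 3-phenylpropanoate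
Product: 20 2,5-bis[4-(benzyloxy)phenyl]-4-hydroxy-3,6-dioxocyclohexa-1,4-dien-1-yl 3-phenylpropanoate
Conditions: CF3CO2H/CH2Cl2 (1:4), 0 °C
Reagents that add atoms: none
Why: Acidolysis of a tert-butyl vinylogous ester (E1 loss of the tert-butyl cation as the alkene), as for a tert-butyl ester; anhydrous acid at this temperature should leave the acyloxyquinone ester and the aryl benzyl ethers in place.

Step 9
Reactants: 21 ethyl (3S)-3-hydroxybutanoate
Product: 22 ethyl (3S)-3-(benzyloxy)butanoate
Conditions: BnOC(=NH)CCl3, CF3SO3H (cat.), CH2Cl2/cyclohexane, 0 → 25 °C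
Reagents that add atoms: benzyl 2,2,2-trichloroacetimidate, N=C(OCc1ccccc1)C(Cl)(Cl)Cl
Why: Acid-catalysed O-benzylation with the trichloroacetimidate; no base is present, so neither retro-aldol cleavage nor elimination occurs, and the C3–O bond is not broken, which keeps the S configuration.

Step 10
Reactants: 22 ethyl (3S)-3-(benzyloxy)butanoate
Product: 23 (3S)-3-(benzyloxy)butanoic acid
Conditions: LiOH, THF/H2O, 0 → 25 °C; then 1 M HCl
Reagents that add atoms: lithium hydroxide, [Li+].[OH-]
Why: Saponification at or below room temperature; the β-benzyloxy group is a poor leaving group under these conditions and the stereocentre is not involved.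

Step 11
Reactants: 20 2,5-bis[4-(benzyloxy)phenyl]-4-hydroxy-3,6-dioxocyclohexa-1,4-dien-1-yl 3-phenylpropanoate; 23 (3S)-3-(benzyloxy)butanoic acid
Product: 25 2,5-bis[4-(benzyloxy)phenyl]-3,6-dioxo-4-[(3-phenylpropanoyl)oxy]cyclohexa-1,4-dien-1-yl (3S)-3-(benzyloxy)butanoate, via acid chloride 24 (not isolated)
Conditions: 23, (COCl)2, DMF (cat.), CH2Cl2, 0 → 25 °C, evaporate; then 20, iPr2NEt, CH2Cl2, −20 → 0 °C
Reagents that add atoms: none
Why: Second O-acylation of a vinylogous carboxylate, now at the only free hydroxyl; the stereocentre is β to the acyl carbon and cannot epimerise, and low temperature with a hindered base should limit acyl exchange between the two active ester sites.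

Step 12
Reactants: 25 2,5-bis[4-(benzyloxy)phenyl]-3,6-dioxo-4-[(3-phenylpropanoyl)oxy]cyclohexa-1,4-dien-1-yl (3S)-3-(benzyloxy)butanoate
Product: 26 2,5-dihydroxy-3,6-bis(4-hydroxyphenyl)-4-[(3-phenylpropanoyl)oxy]phenyl (3S)-3-hydroxybutanoate
Conditions: H2 (1 atm), 10% Pd/C, EtOAc, 25 °C
Reagents that add atoms: none
Why: One catalytic hydrogenation reduces the quinone to the hydroquinone and cleaves the two aryl benzyl ethers and the alkyl benzyl ether by hydrogenolysis; neutral, aprotic conditions disfavour the 1,2-acyl shift, and the C3–O bond of the stereocentre is not benzylic and stays.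

## Compound list

1 | tert-butoxyacetic acid | CC(C)(C)OCC(=O)O | starting material
2 | methyl 2-(tert-butoxy)acetate | COC(=O)COC(C)(C)C | intermediate
3 | 4-(benzyloxy)benzaldehyde | O=Cc1ccc(OCc2ccccc2)cc1 | starting material
4 | methyl (2Z)-3-[4-(benzyloxy)phenyl]-2-tert-butoxyprop-2-enoate | COC(=O)/C(OC(C)(C)C)=C/c1ccc(OCc2ccccc2)cc1 | intermediate (not isolated)
5 | (2Z)-3-[4-(benzyloxy)phenyl]-2-tert-butoxyprop-2-enoic acid | OC(=O)/C(OC(C)(C)C)=C/c1ccc(OCc2ccccc2)cc1 | intermediate
6 | hexacarbonylchromium Cr(CO)6 | O=C=[Cr](=C=O)(=C=O)(=C=O)(=C=O)=C=O | starting material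
7 | (2Z)-3-[4-(benzyloxy)phenyl]-2-tert-butoxyprop-2-enoyl chloride | ClC(=O)/C(OC(C)(C)C)=C/c1ccc(OCc2ccccc2)cc1 | intermediate (not isolated)
8 | sodium pentacarbonyl{(2Z)-3-[4-(benzyloxy)phenyl]-2-tert-butoxyprop-2-enoyl}chromate | [Na+].[O-]C(/C(OC(C)(C)C)=C/c1ccc(OCc2ccccc2)cc1)=[Cr](=C=O)(=C=O)(=C=O)(=C=O)=C=O | intermediate (not isolated)
9 | pentacarbonyl{(2Z)-3-[4-(benzyloxy)phenyl]-2-tert-butoxy-1-methoxyprop-2-en-1-ylidene}chromium | COC(/C(OC(C)(C)C)=C/c1ccc(OCc2ccccc2)cc1)=[Cr](=C=O)(=C=O)(=C=O)(=C=O)=C=O | intermediate
10 | 1-(benzyloxy)-4-ethynylbenzene | C#Cc1ccc(OCc2ccccc2)cc1 | starting material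
11 | lithium [4-(benzyloxy)phenyl]acetylide | [Li]C#Cc1ccc(OCc2ccccc2)cc1 | intermediate (not isolated)
12 | lithium 2-[4-(benzyloxy)phenyl]ethynolate | [Li+].[O-]C#Cc1ccc(OCc2ccccc2)cc1 | intermediate (not isolated)
13 | ({[4-(benzyloxy)phenyl]ethynyl}oxy)tri(propan-2-yl)silane | CC(C)[Si](OC#Cc1ccc(OCc2ccccc2)cc1)(C(C)C)C(C)C | intermediate
14 | tricarbonyl(η6-arene)chromium complex of phenol 15, bound at the central ring | COc1c(-c2ccc(OCc3ccccc3)cc2)c(O[Si](C(C)C)(C(C)C)C(C)C)c(O)c(-c2ccc(OCc3ccccc3)cc2)c1OC(C)(C)C.O=C=[Cr](=C=O)=C=O | intermediate (not isolated)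
15 | 3,6-bis[4-(benzyloxy)phenyl]-5-tert-butoxy-4-methoxy-2-[(triisopropylsilyl)oxy]phenol | COc1c(-c2ccc(OCc3ccccc3)cc2)c(O[Si](C(C)C)(C(C)C)C(C)C)c(O)c(-c2ccc(OCc3ccccc3)cc2)c1OC(C)(C)C | intermediate
16 | 2,5-bis[4-(benzyloxy)phenyl]-3-tert-butoxy-6-[(triisopropylsilyl)oxy]cyclohexa-2,5-diene-1,4-dione | O=C1C(O[Si](C(C)C)(C(C)C)C(C)C)=C(c2ccc(OCc3ccccc3)cc2)C(=O)C(OC(C)(C)C)=C1c1ccc(OCc2ccccc2)cc1 | intermediate (not isolated)
17 | 2,5-bis[4-(benzyloxy)phenyl]-3-tert-butoxy-6-hydroxycyclohexa-2,5-diene-1,4-dione | O=C1C(O)=C(c2ccc(OCc3ccccc3)cc2)C(=O)C(OC(C)(C)C)=C1c1ccc(OCc2ccccc2)cc1 | intermediate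
18 | 3-phenylpropanoyl chloride | O=C(Cl)CCc1ccccc1 | starting material
19 | 2,5-bis[4-(benzyloxy)phenyl]-4-tert-butoxy-3,6-dioxocyclohexa-1,4-dien-1-yl 3-phenylpropanoate | O=C1C(OC(=O)CCc2ccccc2)=C(c2ccc(OCc3ccccc3)cc2)C(=O)C(OC(C)(C)C)=C1c1ccc(OCc2ccccc2)cc1 | intermediate
20 | 2,5-bis[4-(benzyloxy)phenyl]-4-hydroxy-3,6-dioxocyclohexa-1,4-dien-1-yl 3-phenylpropanoate | O=C1C(OC(=O)CCc2ccccc2)=C(c2ccc(OCc3ccccc3)cc2)C(=O)C(O)=C1c1ccc(OCc2ccccc2)cc1 | intermediate
21 | ethyl (3S)-3-hydroxybutanoate | C[C@H](O)CC(=O)OCC | starting material
22 | ethyl (3S)-3-(benzyloxy)butanoate | C[C@H](OCc1ccccc1)CC(=O)OCC | intermediate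
23 | (3S)-3-(benzyloxy)butanoic acid | C[C@H](OCc1ccccc1)CC(=O)O | intermediate
24 | (3S)-3-(benzyloxy)butanoyl chloride | C[C@H](OCc1ccccc1)CC(=O)Cl | intermediate (not isolated)
25 | 2,5-bis[4-(benzyloxy)phenyl]-3,6-dioxo-4-[(3-phenylpropanoyl)oxy]cyclohexa-1,4-dien-1-yl (3S)-3-(benzyloxy)butanoate | C[C@H](OCc1ccccc1)CC(=O)OC1=C(c2ccc(OCc3ccccc3)cc2)C(=O)C(OC(=O)CCc2ccccc2)=C(c2ccc(OCc3ccccc3)cc2)C1=O | intermediate
26 | 2,5-dihydroxy-3,6-bis(4-hydroxyphenyl)-4-[(3-phenylpropanoyl)oxy]phenyl (3S)-3-hydroxybutanoate (CNP0296884.1) | C[C@H](O)CC(=O)Oc1c(O)c(-c2ccc(O)cc2)c(OC(=O)CCc2ccccc2)c(O)c1-c1ccc(O)cc1 | target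

## Step count and least certain steps

Total: 12 steps. Longest linear sequence: 9 steps (1, 2, 3, 5, 6, 7, 8, 11, 12).

**Step 5 (key step, new method).**
- What may go wrong: insertion of the ynol ether may stop at the oxygen-stabilised dienylcarbene without CO uptake; the ring may close without CO to a five-membered ring; the alkyne may insert the other way round; or the intermediate ketene may take up a second, electron-rich alkyne. All follow from the unusually stabilised carbene formed after insertion and the high nucleophilicity of 13.
- Fallback (known chemistry; sets out from acid chloride 18, the only compound of the route it uses, and returns at 20): the benzannulation is given up and the oxygen differentiation is traded for one statistical step. Tetrabromo-1,4-benzoquinone is treated with NaOMe in MeOH to give 2,5-dibromo-3,6-dimethoxycyclohexa-2,5-diene-1,4-dione F1. Double Suzuki coupling with 4-(benzyloxy)phenylboronic acid (Pd(PPh3)4, zerovalent palladium, K2CO3, dioxane/H2O) gives 2,5-bis[4-(benzyloxy)phenyl]-3,6-dimethoxycyclohexa-2,5-diene-1,4-dione F2. Aqueous NaOH in MeOH hydrolyses both vinylogous methyl esters to 2,5-bis[4-(benzyloxy)phenyl]-3,6-dihydroxycyclohexa-2,5-diene-1,4-dione F3. One equivalent of 18 with iPr2NEt should then give 20 beside diester and unchanged F3, which are separated, and F3 is recycled.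

**Step 3.**
- What may go wrong: electron transfer from the strongly reducing chromate dianion to the conjugated acid chloride, or conjugate addition, in place of acyl substitution; loss of the tert-butyl enol ether while the chloride is made.
- Fallback (sets out from 6 and aldehyde 3, returns at 9): the C=C bond is built on a preformed carbene. tert-Butoxymethyllithium F4 (from tert-butyl methyl ether with s-BuLi/KOt-Bu, then LiBr) adds to 6 to give lithium pentacarbonyl(tert-butoxyacetyl)chromate F5. Methylation with Me3OBF4 gives pentacarbonyl(2-tert-butoxy-1-methoxyethylidene)chromium F6. Its acidic α-CH2 group is condensed with 3 (Et3N, Me3SiCl, CH2Cl2, 25 °C), the aldol condensation used to turn alkyl(alkoxy)carbene complexes into styryl ones, to give 9.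

**Step 6.**
- What may go wrong: slow oxidation of the hindered, hexasubstituted phenol; early loss of the silyl group, which opens the ortho-quinone path with the methyl group retained; acid-promoted loss of the tert-butyl group once the quinone is formed.
- Fallback (sets out from 15, returns at 17): the ortho-quinone path is used on purpose and acid is avoided. Desilylation (Bu4NF/AcOH, THF, 0 °C) gives 3,6-bis[4-(benzyloxy)phenyl]-4-tert-butoxy-5-methoxybenzene-1,2-diol F7. Ag2O (MgSO4, Et2O) oxidises it to 3,6-bis[4-(benzyloxy)phenyl]-4-tert-butoxy-5-methoxycyclohexa-3,5-diene-1,2-dione F8. LiOH in THF/H2O at 0 °C then hydrolyses the methyl vinylogous ester by addition–elimination at the methoxy-bearing carbon, not at the shielded tert-butoxy-bearing one, which gives the anion of 17, the para-quinone tautomer.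

**Step 2.**
- What may go wrong: reversal of the aldol addition and incomplete dehydration with the hindered α-tert-butoxy ester and the electron-rich aldehyde.
- Fallback (sets out from aldehyde 3, returns at ester 4): Horner–Wadsworth–Emmons olefination with methyl 2-tert-butoxy-2-(dimethoxyphosphoryl)acetate F9 (from methyl 2-diazo-2-(dimethoxyphosphoryl)acetate and tert-butanol by Rh2(OAc)4-catalysed O–H insertion), NaH, THF, 0 °C. The olefination is irreversible, and either alkene geometry can be carried on because the double bond ends inside the aromatic ring.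

**Step 12.**
- What may go wrong: 1,2-acyl shift between neighbouring oxygens of the hydroquinone while the slower hydrogenolysis of the secondary alkyl benzyl ether is awaited; reoxidation on work-up.
- Fallback (sets out from 25, returns at 26): all three benzyl ethers are cleaved at the quinone level with BCl3 and pentamethylbenzene (CH2Cl2, −78 °C) to give 2,5-bis(4-hydroxyphenyl)-3,6-dioxo-4-[(3-phenylpropanoyl)oxy]cyclohexa-1,4-dien-1-yl (3S)-3-hydroxybutanoate F10. The quinone is then reduced with aqueous Na2S2O4 in EtOAc, so the hydroquinone appears only in a last, fast, metal-free and faintly acidic operation.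

## Further compounds

F1 | step 5 | 2,5-dibromo-3,6-dimethoxycyclohexa-2,5-diene-1,4-dione | COC1=C(Br)C(=O)C(OC)=C(Br)C1=O
F2 | step 5 | 2,5-bis[4-(benzyloxy)phenyl]-3,6-dimethoxycyclohexa-2,5-diene-1,4-dione | COC1=C(c2ccc(OCc3ccccc3)cc2)C(=O)C(OC)=C(c2ccc(OCc3ccccc3)cc2)C1=O
F3 | step 5 | 2,5-bis[4-(benzyloxy)phenyl]-3,6-dihydroxycyclohexa-2,5-diene-1,4-dione | OC1=C(c2ccc(OCc3ccccc3)cc2)C(=O)C(O)=C(c2ccc(OCc3ccccc3)cc2)C1=O
F4 | step 3 | tert-butoxymethyllithium | [Li]COC(C)(C)C
F5 | step 3 | lithium pentacarbonyl(tert-butoxyacetyl)chromate | [Li+].[O-]C(COC(C)(C)C)=[Cr](=C=O)(=C=O)(=C=O)(=C=O)=C=O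
F6 | step 3 | pentacarbonyl(2-tert-butoxy-1-methoxyethylidene)chromium | COC(COC(C)(C)C)=[Cr](=C=O)(=C=O)(=C=O)(=C=O)=C=O
F7 | step 6 | 3,6-bis[4-(benzyloxy)phenyl]-4-tert-butoxy-5-methoxybenzene-1,2-diol | COc1c(-c2ccc(OCc3ccccc3)cc2)c(O)c(O)c(-c2ccc(OCc3ccccc3)cc2)c1OC(C)(C)C
F8 | step 6 | 3,6-bis[4-(benzyloxy)phenyl]-4-tert-butoxy-5-methoxycyclohexa-3,5-diene-1,2-dione | COC1=C(c2ccc(OCc3ccccc3)cc2)C(=O)C(=O)C(c2ccc(OCc3ccccc3)cc2)=C1OC(C)(C)C
F9 | step 2 | methyl 2-tert-butoxy-2-(dimethoxyphosphoryl)acetate | COC(=O)C(OC(C)(C)C)P(=O)(OC)OC
F10 | step 12 | 2,5-bis(4-hydroxyphenyl)-3,6-dioxo-4-[(3-phenylpropanoyl)oxy]cyclohexa-1,4-dien-1-yl (3S)-3-hydroxybutanoate | C[C@H](O)CC(=O)OC1=C(c2ccc(O)cc2)C(=O)C(OC(=O)CCc2ccccc2)=C(c2ccc(O)cc2)C1=O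
A1 | alternative 1 | atromentin | O=C1C(O)=C(c2ccc(O)cc2)C(=O)C(O)=C1c1ccc(O)cc1
A2 | alternative 1 | 4-hydroxyphenylpyruvic acid | O=C(O)C(=O)Cc1ccc(O)cc1
A3 | alternative 2 | 2',3',5',6'-tetramethoxy-1,1':4',1''-terphenyl-4,4''-diol | COc1c(OC)c(-c2ccc(O)cc2)c(OC)c(OC)c1-c1ccc(O)cc1
A4 | alternative 2 | 1-methoxy-3-(trimethylsilyloxy)buta-1,3-diene | CO/C=C/C(=C)O[Si](C)(C)C
A5 | alternative 2 | 1,2,4,5-tetramethoxy-3,6-bis[1-(phenylsulfonyl)ethenyl]benzene | COc1c(OC)c(C(=C)S(=O)(=O)c2ccccc2)c(OC)c(OC)c1C(=C)S(=O)(=O)c1ccccc1
A6 | alternative 3 | 4,7-bis[4-(benzyloxy)phenyl]-5,6-di-tert-butoxy-2,2-diisopropyl-1,3,2-benzodioxasilole | CC(C)[Si]1(C(C)C)Oc2c(O1)c(-c1ccc(OCc3ccccc3)cc1)c(OC(C)(C)C)c(OC(C)(C)C)c2-c1ccc(OCc2ccccc2)cc1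
A7 | alternative 3 | bis({[4-(benzyloxy)phenyl]ethynyl}oxy)di(propan-2-yl)silane | CC(C)[Si](OC#Cc1ccc(OCc2ccccc2)cc1)(OC#Cc1ccc(OCc2ccccc2)cc1)C(C)C
A8 | alternative 3 | di-tert-butoxyethyne | CC(C)(C)OC#COC(C)(C)C
A9 | alternative 3 | chlorotris(triphenylphosphine)rhodium RhCl(PPh3)3 | Cl[Rh-3]([P+](c1ccccc1)(c1ccccc1)c1ccccc1)([P+](c1ccccc1)(c1ccccc1)c1ccccc1)[P+](c1ccccc1)(c1ccccc1)c1ccccc1
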